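## Retrosynthetic overview

1. The cyclohexene of target 48 is cut by a retro-[4+2] into two 14-membered monomers, keto-enoate dienophile 21 and (1Z,3E)-triene 47; this cycloaddition is the last step.
2. Dienophile 21 is opened at its enoate alkene (tandem oxidation/intramolecular Wittig). Its chain comes from (R)-citronellal, methyl (S)-lactate and the L-valine-derived hydroxy ester 11, the last two joined by SN2 with inversion.
3. Triene 47 is opened at T4–T5 (B-alkyl Suzuki). T12 and T14 come from chelation-controlled MeMgBr addition and 1,3-anti reduction after an aldol union of methyl ketone 30 with iodo-dienal 37 (from propargyl alcohol by anti-carbomagnesiation).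
4. Ketone 30 carries the tetrahydropyran in from Cyrene: T11 is bought, T8 is set by face-selective MeMgBr addition, T7 by trans-selective C-glycosylation.
5. Ring order: tetrahydropyran (present in Cyrene) → the two 14-membered rings (in parallel) → cyclohexene.

Locants: D1–D14 are the ring carbons of 21 (D1 CH-iPr, D3 C=O, D4 CHMe, D8 CHMe, D10 C=O, D11=D12(CO2Me), D14 C=O). T1–T14 are the ring carbons of 47 (T1 bears the isopropenyl group T15(=T16)T17, T3=T4 alkene, T7 and T11 ether-bridged, T8 C(Me)OAc, T12 C(Me)OH, T14 CHOAc).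

Assumption: tert-butyl (S)-2-hydroxy-3-methylbutanoate (11, made from L-valine) and Cyrene (22, from cellulose) are taken as purchasable, like 1, 6 and 31.

## Route

Step 1
Reactants: 1 (R)-citronellal, (3R)-3,7-dimethyloct-6-enal
Product: 2 (4R)-4,8-dimethylnona-1,7-diene
Conditions: Ph3PCH3Br, KOtBu, THF, 0 °C → rt
Reagents that add atoms: methyltriphenylphosphonium bromide, C[P+](c1ccccc1)(c1ccccc1)c1ccccc1.[Br-]
Why: Wittig methylenation of the aldehyde gives the terminal alkene that later becomes D10–D11, and the remote D8 stereocentre bought in 1 is untouched.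

Step 2
Reactants: 2 (4R)-4,8-dimethylnona-1,7-diene
Product: 4 (4R)-4-methylhept-6-en-1-ol, via (4R)-4-methylhept-6-enal 3 (not isolated)
Conditions: O3 (1.0 equiv), CH2Cl2/MeOH, −78 °C; then NaBH4, −78 → 0 °C
Reagents that add atoms: ozone, [O-][O+]=O
Why: Chemoselective ozonolysis cleaves the electron-rich trisubstituted alkene much faster than the monosubstituted one, and borohydride reduction in the same pot gives the primary alcohol at D5.

Step 3
Reactants: 4 (4R)-4-methylhept-6-en-1-ol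
Product: 5 (4R)-7-bromo-4-methylhept-1-ene
Conditions: CBr4, PPh3, CH2Cl2, 0 °C
Reagents that add atoms: carbon tetrabromide, BrC(Br)(Br)Br
Why: The Appel reaction converts the primary alcohol into the bromide without touching the alkene or the stereocentre.

Step 4
Reactants: 6 methyl (S)-lactate, methyl (2S)-2-hydroxypropanoate
Product: 7 methyl (2S)-2-{[(trifluoromethyl)sulfonyl]oxy}propanoate
Conditions: Tf2O, 2,6-lutidine, CH2Cl2, −78 → 0 °C
Reagents that add atoms: trifluoromethanesulfonic anhydride, O=S(=O)(OS(=O)(=O)C(F)(F)F)C(F)(F)F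
Why: O-Sulfonylation with retention gives an α-triflyloxy ester activated for SN2 displacement.

Step 5
Reactants: 5 (4R)-7-bromo-4-methylhept-1-ene; 7 methyl (2S)-2-{[(trifluoromethyl)sulfonyl]oxy}propanoate
Product: 9 methyl (2S,6R)-2,6-dimethylnon-8-enoate, via Grignard reagent 8 (not isolated)
Conditions: Mg, THF, rt; then 7, ZnCl2 (10 mol %), THF, 0 °C
Reagents that add atoms: none
Why: Zinc-catalysed sp3–sp3 coupling of the Grignard reagent with the α-triflyloxy ester is an SN2 displacement with inversion, so (S)-lactate delivers the (S)-methyl stereocentre D4.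

Step 6
Reactants: 9 methyl (2S,6R)-2,6-dimethylnon-8-enoate
Product: 10 tert-butyl (4S,8R)-4,8-dimethyl-3-oxoundec-10-enoate
Conditions: tBuOAc, LiN(iPr)2, THF, −78 °C; then 9, −78 → −20 °C
Reagents that add atoms: tert-butyl acetate, CC(=O)OC(C)(C)C
Why: Crossed Claisen condensation with excess lithium tert-butyl acetate gives the β-keto ester, whose immediate deprotonation between the carbonyls protects D4 from epimerisation.

Step 7
Reactants: 11 tert-butyl (2S)-2-hydroxy-3-methylbutanoate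
Product: 12 tert-butyl (2S)-3-methyl-2-{[(trifluoromethyl)sulfonyl]oxy}butanoate
Conditions: Tf2O, 2,6-lutidine, CH2Cl2, −78 → 0 °C
Reagents that add atoms: trifluoromethanesulfonic anhydride, O=S(=O)(OS(=O)(=O)C(F)(F)F)C(F)(F)F
Why: O-Sulfonylation with retention turns the valine-derived carbinol into an SN2-active α-triflyloxy ester.

Step 8
Reactants: 10 tert-butyl (4S,8R)-4,8-dimethyl-3-oxoundec-10-enoate; 12 tert-butyl (2S)-3-methyl-2-{[(trifluoromethyl)sulfonyl]oxy}butanoate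
Product: 13 di-tert-butyl (2S)-3-[(2S,6R)-2,6-dimethylnon-8-enoyl]-2-(propan-2-yl)butanedioate (both C3 epimers)
Conditions: NaH, THF, 0 °C; then 12, 0 °C → rt
Reagents that add atoms: none
Why: SN2 C-alkylation of the soft β-keto ester enolate by the α-triflyloxy ester goes with inversion, so the (S)-hydroxy ester gives the D1 configuration of the target (CIP label S here, R after decarboxylation); the new D2 centre is removed in step 9.

Step 9
Reactants: 13 di-tert-butyl (2S)-3-[(2S,6R)-2,6-dimethylnon-8-enoyl]-2-(propan-2-yl)butanedioate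
Product: 14 (2R,5S,9R)-5,9-dimethyl-4-oxo-2-(propan-2-yl)dodec-11-enoic acid
Conditions: CF3CO2H/CH2Cl2 (1:3), rt; then toluene, 80 °C
Reagents that add atoms: none
Why: Acidolysis of both tert-butyl esters and thermal decarboxylation of the β-keto acid leave the γ-keto acid (1,4-dicarbonyl D14/D3) with D1 and D4 intact.

Step 10
Reactants: 14 (2R,5S,9R)-5,9-dimethyl-4-oxo-2-(propan-2-yl)dodec-11-enoic acid
Product: 17 (3R,6S,10R)-1-bromo-6,10-dimethyl-3-(propan-2-yl)tridec-12-ene-2,5-dione, via mixed carbonic anhydride 15 (not isolated), via diazoketone 16 (not isolated)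
Conditions: iBuOCOCl, N-methylmorpholine, THF, −15 °C; CH2N2, Et2O, 0 °C; then 48% aq HBr, 0 °C
Reagents that add atoms: diazomethane, C=[N+]=[N-]; hydrogen bromide, Br
Why: Acylation of diazomethane by the mixed anhydride (first stage of an Arndt–Eistert sequence) and hydrobromic acid cleavage of the diazoketone give the bromomethyl ketone D13–D14 under conditions that do not enolise D1.

Step 11
Reactants: 17 (3R,6S,10R)-1-bromo-6,10-dimethyl-3-(propan-2-yl)tridec-12-ene-2,5-dione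
Product: 18 (3R,6S,10R)-1-bromo-13-hydroxy-6,10-dimethyl-3-(propan-2-yl)tridecane-2,5,12-trione
Conditions: RuCl3 (1 mol %), KHSO5 (as 2KHSO5·KHSO4·K2SO4), NaHCO3, EtOAc/MeCN/H2O, rt, 20 min
Reagents that add atoms: potassium peroxymonosulfate, [K+].[O-]S(=O)(=O)OO; water, O
Why: RuO4-catalysed ketohydroxylation converts the terminal alkene regioselectively into the 1-hydroxy-2-ketone, installing the D10 carbonyl and D11 at the alcohol level.

Step 12
Reactants: 18 (3R,6S,10R)-1-bromo-13-hydroxy-6,10-dimethyl-3-(propan-2-yl)tridecane-2,5,12-trione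
Product: 19 methyl (5R,8S,12R)-15-hydroxy-8,12-dimethyl-4,7,14-trioxo-5-(propan-2-yl)-2-(triphenyl-λ5-phosphanylidene)pentadecanoate
Conditions: Ph3P=CHCO2Me (2.0 equiv), CH2Cl2, rt; filtration through neutral alumina
Reagents that add atoms: methyl (triphenyl-λ5-phosphanylidene)acetate, COC(=O)C=P(c1ccccc1)(c1ccccc1)c1ccccc1
Why: C-Alkylation of the stabilised ylide by the α-bromo ketone and transylidation by the second equivalent give the disubstituted stabilised ylide at D12, which does not react with the ketones present.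

Step 13
Reactants: 19 methyl (5R,8S,12R)-15-hydroxy-8,12-dimethyl-4,7,14-trioxo-5-(propan-2-yl)-2-(triphenyl-λ5-phosphanylidene)pentadecanoate
Product: 21 methyl (1E,5R,9S,12R)-5,9-dimethyl-3,10,13-trioxo-12-(propan-2-yl)cyclotetradec-1-ene-1-carboxylate, via ylide keto-aldehyde 20 (not isolated)
Conditions: MnO2 (excess), CH2Cl2 (0.5 mM), rt → 40 °C
Reagents that add atoms: none
Why: MnO2 oxidises the α-hydroxy ketone to the keto-aldehyde, which is trapped at high dilution by intramolecular Wittig reaction (tandem oxidation–Wittig macrocyclisation) to give the (E)-enoate with the ester trans to the D10 ketone.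

Step 14
Reactants: 22 Cyrene, (1S,5R)-6,8-dioxabicyclo[3.2.1]octan-4-one
Product: 23 (1S,4S,5R)-4-methyl-6,8-dioxabicyclo[3.2.1]octan-4-ol
Conditions: MeMgBr, THF, −78 → 0 °C
Reagents that add atoms: methylmagnesium bromide, C[Mg]Br
Why: Grignard 1,2-addition occurs from the face opposite the 1,6-anhydro bridge of the rigid bicycle, setting T8 with the hydroxyl syn to the bridge under control of the bought T11 centre.

Step 15
Reactants: 23 (1S,4S,5R)-4-methyl-6,8-dioxabicyclo[3.2.1]octan-4-ol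
Product: 24 [(2S,5S)-5,6-bis(acetyloxy)-5-methyloxan-2-yl]methyl acetate (both C6 anomers)
Conditions: Ac2O, TMSOTf (10 mol %), CH2Cl2, 0 °C
Reagents that add atoms: acetic anhydride, CC(=O)OC(C)=O
Why: Lewis-acid acetolysis cleaves the 1,6-anhydro bridge to the pyranosyl acetate while the tertiary alcohol is acetylated, so the T8 acetate of the target is in place before any other tertiary hydroxyl exists.

Step 16
Reactants: 24 [(2S,5S)-5,6-bis(acetyloxy)-5-methyloxan-2-yl]methyl acetate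
Product: 25 [(2S,5S,6R)-5-(acetyloxy)-5-methyl-6-[(trimethylsilyl)ethynyl]oxan-2-yl]methyl acetate
Conditions: Bu3SnC≡CSiMe3, TMSOTf (1.2 equiv), CH2Cl2, −40 → 0 °C
Reagents that add atoms: tributyl[(trimethylsilyl)ethynyl]stannane, CCCC[Sn](CCCC)(CCCC)C#C[Si](C)(C)C
Why: In this Lewis-acid C-glycosylation the oxocarbenium ion, bridged by the neighbouring T8 acetate, is attacked by the alkynylstannane trans to that acetate and trans to the T11 substituent (axial attack), setting T7.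

Step 17
Reactants: 25 [(2S,5S,6R)-5-(acetyloxy)-5-methyl-6-[(trimethylsilyl)ethynyl]oxan-2-yl]methyl acetate
Product: 26 (2R,3S,6S)-2-ethynyl-6-(hydroxymethyl)-3-methyloxan-3-yl acetate
Conditions: K2CO3 (cat.), MeOH, 0 °C
Reagents that add atoms: none
Why: Mild methanolysis removes the C-silyl group and the unhindered primary acetate while the hindered tertiary acetate survives.

Step 18
Reactants: 26 (2R,3S,6S)-2-ethynyl-6-(hydroxymethyl)-3-methyloxan-3-yl acetate
Product: 27 (2R,3S,6S)-2-ethenyl-6-(hydroxymethyl)-3-methyloxan-3-yl acetate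
Conditions: H2 (1 atm), Pd/CaCO3 poisoned with Pb(OAc)2, quinoline, EtOAc, rt
Reagents that add atoms: none
Why: Semi-hydrogenation over poisoned palladium stops at the terminal alkene needed for the later hydroboration.

Step 19
Reactants: 27 (2R,3S,6S)-2-ethenyl-6-(hydroxymethyl)-3-methyloxan-3-yl acetate
Product: 28 (2R,3S,6S)-2-ethenyl-6-formyl-3-methyloxan-3-yl acetate
Conditions: Dess–Martin periodinane, NaHCO3, CH2Cl2, 0 °C → rt
Reagents that add atoms: none
Why: Buffered Dess–Martin oxidation gives the α-alkoxy aldehyde without epimerising T11.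

Step 20
Reactants: 28 (2R,3S,6S)-2-ethenyl-6-formyl-3-methyloxan-3-yl acetate
Product: 30 (2R,3S,6S)-6-acetyl-2-ethenyl-3-methyloxan-3-yl acetate, via α-silyl ketone 29 (not isolated)
Conditions: Me3SiCHN2, CH2Cl2/hexane, 0 °C → rt; then HCl/MeOH, 0 °C
Reagents that add atoms: (trimethylsilyl)diazomethane, C[Si](C)(C)C=[N+]=[N-]
Why: Büchner–Curtius–Schlotterbeck homologation (diazoalkane addition then hydride shift) gives the α-silyl ketone, which is protodesilylated to the methyl ketone without base that could epimerise T11 or cleave the acetate.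

Step 21
Reactants: 31 prop-2-yn-1-ol
Product: 33 (2Z)-3-iodo-2-(prop-1-en-2-yl)prop-2-en-1-ol, via cyclic vinylmagnesium alkoxide 32 (not isolated)
Conditions: CH2=C(CH3)MgBr (3.5 equiv), THF, reflux; then I2, −78 → 0 °C
Reagents that add atoms: isopropenylmagnesium bromide, CC(=C)[Mg]Br; iodine, [I][I]
Why: Chelation-directed anti-carbomagnesiation of the propargylic alkoxide puts the isopropenyl group on the proximal carbon and magnesium on the terminal carbon cis to the CH2O group, and iodinolysis with retention gives the (Z)-iodide that fixes the T1=T2 geometry.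

Step 22
Reactants: 33 (2Z)-3-iodo-2-(prop-1-en-2-yl)prop-2-en-1-ol
Product: 34 (2Z)-2-(prop-1-en-2-yl)hex-2-en-4-yn-1-ol
Conditions: propyne, Pd(PPh3)2Cl2 (3 mol %), CuI (6 mol %), Et3N, THF, 0 °C → rt
Reagents that add atoms: propyne, CC#C
Why: Sonogashira coupling replaces iodide by the propynyl group with retention of the alkene geometry.

Step 23
Reactants: 34 (2Z)-2-(prop-1-en-2-yl)hex-2-en-4-yn-1-ol
Product: 36 (2Z,4E)-5-iodo-2-(prop-1-en-2-yl)hexa-2,4-dien-1-ol, via alkenylzirconocene 35 (not isolated)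
Conditions: Cp2Zr(H)Cl (2.5 equiv), THF, rt; then I2, −78 °C
Reagents that add atoms: iodine, [I][I]
Why: Syn hydrozirconation of the methyl-substituted alkyne places zirconium on the methyl-bearing carbon remote from the diene, and iodinolysis with retention gives the (E)-2-iodoalkene that fixes the T3=T4 geometry.

Step 24
Reactants: 36 (2Z,4E)-5-iodo-2-(prop-1-en-2-yl)hexa-2,4-dien-1-ol
Product: 37 (2Z,4E)-5-iodo-2-(prop-1-en-2-yl)hexa-2,4-dienal
Conditions: MnO2, CH2Cl2, rt; used at once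
Reagents that add atoms: none
Why: MnO2 oxidises the allylic alcohol to the non-enolisable dienal without isomerising either alkene.

Step 25
Reactants: 30 (2R,3S,6S)-6-acetyl-2-ethenyl-3-methyloxan-3-yl acetate; 37 (2Z,4E)-5-iodo-2-(prop-1-en-2-yl)hexa-2,4-dienal
Product: 39 (2R,3S,6S)-2-ethenyl-6-[(4Z,6E)-3-hydroxy-7-iodo-4-(prop-1-en-2-yl)octa-4,6-dienoyl]-3-methyloxan-3-yl acetate (both carbinol epimers), via boron enolate 38 (not isolated)
Conditions: 30, Bu2BOTf, iPr2NEt, CH2Cl2, −78 °C; then 37, −78 → −20 °C; pH 7 buffer/MeOH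
Reagents that add atoms: none
Why: In this boron-mediated aldol addition the dibutylboron enolate forms on the methyl side and adds 1,2 to the dienal, making the T13–T14 bond; the T14 configuration is not relied on because steps 29 and 30 reset it.

Step 26
Reactants: 39 (2R,3S,6S)-2-ethenyl-6-[(4Z,6E)-3-hydroxy-7-iodo-4-(prop-1-en-2-yl)octa-4,6-dienoyl]-3-methyloxan-3-yl acetate
Product: 40 (2R,3S,6S)-2-ethenyl-6-[(4Z,6E)-7-iodo-4-(prop-1-en-2-yl)-3-[(triethylsilyl)oxy]octa-4,6-dienoyl]-3-methyloxan-3-yl acetate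
Conditions: Et3SiOTf, 2,6-lutidine, CH2Cl2, −78 °C
Reagents that add atoms: triethylsilyl trifluoromethanesulfonate, CC[Si](CC)(CC)OS(=O)(=O)C(F)(F)F
Why: Silylation makes the T14 oxygen non-acidic and non-chelating, so that only the ring oxygen can direct the next addition.

Step 27
Reactants: 40 (2R,3S,6S)-2-ethenyl-6-[(4Z,6E)-7-iodo-4-(prop-1-en-2-yl)-3-[(triethylsilyl)oxy]octa-4,6-dienoyl]-3-methyloxan-3-yl acetate
Product: 41 (2R,3S,6S)-2-ethenyl-6-[(2R,5Z,7E)-2-hydroxy-8-iodo-5-(prop-1-en-2-yl)-4-[(triethylsilyl)oxy]nona-5,7-dien-2-yl]-3-methyloxan-3-yl acetate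
Conditions: MeMgBr (3 equiv), THF, −78 °C
Reagents that add atoms: methylmagnesium bromide, C[Mg]Br
Why: In this Cram-chelate addition magnesium bridges the ketone and the ring oxygen and methyl attacks from the side of the T11 hydrogen, setting T12 as (R); at −78 °C the hindered tertiary acetate and the alkenyl iodide are left alone.

Step 28
Reactants: 41 (2R,3S,6S)-2-ethenyl-6-[(2R,5Z,7E)-2-hydroxy-8-iodo-5-(prop-1-en-2-yl)-4-[(triethylsilyl)oxy]nona-5,7-dien-2-yl]-3-methyloxan-3-yl acetate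
Product: 42 (2R,3S,6S)-6-[(2R,5Z,7E)-2,4-dihydroxy-8-iodo-5-(prop-1-en-2-yl)nona-5,7-dien-2-yl]-2-ethenyl-3-methyloxan-3-yl acetate (both C4 epimers of the side chain)
Conditions: HF·pyridine, pyridine, THF, 0 °C
Reagents that add atoms: none
Why: Buffered fluoride cleaves the Si–O bond without touching the acetate or the acid-sensitive dienyl carbinol.

Step 29
Reactants: 42 (2R,3S,6S)-6-[(2R,5Z,7E)-2,4-dihydroxy-8-iodo-5-(prop-1-en-2-yl)nona-5,7-dien-2-yl]-2-ethenyl-3-methyloxan-3-yl acetate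
Product: 43 (2R,3S,6S)-2-ethenyl-6-[(2R,5Z,7E)-2-hydroxy-8-iodo-4-oxo-5-(prop-1-en-2-yl)nona-5,7-dien-2-yl]-3-methyloxan-3-yl acetate
Conditions: MnO2, CH2Cl2, rt; used at once
Reagents that add atoms: none
Why: MnO2 oxidises only the allylic secondary alcohol, converging both T14 epimers into a single β-hydroxy ketone.

Step 30
Reactants: 43 (2R,3S,6S)-2-ethenyl-6-[(2R,5Z,7E)-2-hydroxy-8-iodo-4-oxo-5-(prop-1-en-2-yl)nona-5,7-dien-2-yl]-3-methyloxan-3-yl acetate
Product: 44 (2R,3S,6S)-6-[(2R,4R,5Z,7E)-2,4-dihydroxy-8-iodo-5-(prop-1-en-2-yl)nona-5,7-dien-2-yl]-2-ethenyl-3-methyloxan-3-yl acetate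
Conditions: Me4NBH(OAc)3, MeCN/AcOH, −30 °C
Reagents that add atoms: none
Why: In this Evans–Saksena reduction hydride is delivered intramolecularly from the acetoxyborohydride bound to the T12 hydroxyl, giving the 1,3-anti diol and hence (R) at T14.

Step 31
Reactants: 44 (2R,3S,6S)-6-[(2R,4R,5Z,7E)-2,4-dihydroxy-8-iodo-5-(prop-1-en-2-yl)nona-5,7-dien-2-yl]-2-ethenyl-3-methyloxan-3-yl acetate
Product: 46 (1S,2R,4R,5Z,7E,11R,12S)-2,4-dihydroxy-2,8,12-trimethyl-5-(prop-1-en-2-yl)-15-oxabicyclo[9.3.1]pentadeca-5,7-dien-12-yl acetate, via B-alkyl-9-BBN 45 (not isolated)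
Conditions: 9-BBN (4 equiv), THF, 0 °C → rt; then slow addition to Pd(dppf)Cl2 (20 mol %), AsPh3, Cs2CO3, DMF/THF/H2O (1 mM), 50 °C
Reagents that add atoms: none
Why: 9-BBN hydroborates the monosubstituted vinyl group in preference to the conjugated, more substituted alkenes, and intramolecular B-alkyl Suzuki–Miyaura coupling with the alkenyl iodide (retention) closes the 14-membered ring at T4–T5; the T14 alcohol is left unacylated here so that zerovalent palladium meets no allylic acetate.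

Step 32
Reactants: 46 (1S,2R,4R,5Z,7E,11R,12S)-2,4-dihydroxy-2,8,12-trimethyl-5-(prop-1-en-2-yl)-15-oxabicyclo[9.3.1]pentadeca-5,7-dien-12-yl acetate
Product: 47 (1S,2R,4R,5Z,7E,11R,12S)-2-hydroxy-2,8,12-trimethyl-5-(prop-1-en-2-yl)-15-oxabicyclo[9.3.1]pentadeca-5,7-diene-4,12-diyl diacetate
Conditions: Ac2O, pyridine, DMAP (5 mol %), CH2Cl2, 0 °C
Reagents that add atoms: acetic anhydride, CC(=O)OC(C)=O
Why: Acylation takes the secondary allylic alcohol only, because the hindered tertiary T12 hydroxyl does not react under these conditions.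

Step 33
Reactants: 21 methyl (1E,5R,9S,12R)-5,9-dimethyl-3,10,13-trioxo-12-(propan-2-yl)cyclotetradec-1-ene-1-carboxylate; 47 (1S,2R,4R,5Z,7E,11R,12S)-2-hydroxy-2,8,12-trimethyl-5-(prop-1-en-2-yl)-15-oxabicyclo[9.3.1]pentadeca-5,7-diene-4,12-diyl diacetate
Product: 48 CNP0235363.2 (target)
Conditions: toluene (1 M), BHT (cat.), 90 °C, 48 h; HPLC
Reagents that add atoms: none
Why: In this intermolecular Diels–Alder reaction the s-cis isopropenyl diene (T16=T15–T1=T2) adds suprafacially to the ene-dione ester with the ester endo and with attack on the open peripheral face of each macrocycle (the allylic T14 centre biasing the diene face), which forms the cyclohexene and sets D11, D12 and T2 under control of the existing stereocentres.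

## Compound list

1 | (R)-citronellal, (3R)-3,7-dimethyloct-6-enal | CC(C)=CCC[C@@H](C)CC=O | starting material
2 | (4R)-4,8-dimethylnona-1,7-diene | CC(C)=CCC[C@@H](C)CC=C | intermediate
3 | (4R)-4-methylhept-6-enal | O=CCC[C@@H](C)CC=C | intermediate
4 | (4R)-4-methylhept-6-en-1-ol | OCCC[C@@H](C)CC=C | intermediate
5 | (4R)-7-bromo-4-methylhept-1-ene | BrCCC[C@@H](C)CC=C | intermediate
6 | methyl (2S)-2-hydroxypropanoate | C[C@H](O)C(=O)OC | starting material
7 | methyl (2S)-2-{[(trifluoromethyl)sulfonyl]oxy}propanoate | C[C@H](OS(=O)(=O)C(F)(F)F)C(=O)OC | intermediate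
8 | [(4R)-4-methylhept-6-en-1-yl]magnesium bromide | Br[Mg]CCC[C@@H](C)CC=C | intermediate
9 | methyl (2S,6R)-2,6-dimethylnon-8-enoate | COC(=O)[C@@H](C)CCC[C@@H](C)CC=C | intermediate
10 | tert-butyl (4S,8R)-4,8-dimethyl-3-oxoundec-10-enoate | CC(C)(C)OC(=O)CC(=O)[C@@H](C)CCC[C@@H](C)CC=C | intermediate
11 | tert-butyl (2S)-2-hydroxy-3-methylbutanoate | CC(C)[C@H](O)C(=O)OC(C)(C)C | starting material
12 | tert-butyl (2S)-3-methyl-2-{[(trifluoromethyl)sulfonyl]oxy}butanoate | CC(C)[C@H](OS(=O)(=O)C(F)(F)F)C(=O)OC(C)(C)C | intermediate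
13 | di-tert-butyl (2S)-3-[(2S,6R)-2,6-dimethylnon-8-enoyl]-2-(propan-2-yl)butanedioate, C3 epimers | CC(C)[C@@H](C(C(=O)OC(C)(C)C)C(=O)[C@@H](C)CCC[C@@H](C)CC=C)C(=O)OC(C)(C)C | intermediate
14 | (2R,5S,9R)-5,9-dimethyl-4-oxo-2-(propan-2-yl)dodec-11-enoic acid | CC(C)[C@@H](CC(=O)[C@@H](C)CCC[C@@H](C)CC=C)C(=O)O | intermediate
15 | mixed anhydride of 14 with isobutyl hydrogen carbonate | CC(C)COC(=O)OC(=O)[C@@H](C(C)C)CC(=O)[C@@H](C)CCC[C@@H](C)CC=C | intermediate
16 | (3R,6S,10R)-1-diazo-6,10-dimethyl-3-(propan-2-yl)tridec-12-ene-2,5-dione | [N-]=[N+]=CC(=O)[C@@H](C(C)C)CC(=O)[C@@H](C)CCC[C@@H](C)CC=C | intermediate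
17 | (3R,6S,10R)-1-bromo-6,10-dimethyl-3-(propan-2-yl)tridec-12-ene-2,5-dione | BrCC(=O)[C@@H](C(C)C)CC(=O)[C@@H](C)CCC[C@@H](C)CC=C | intermediate
18 | (3R,6S,10R)-1-bromo-13-hydroxy-6,10-dimethyl-3-(propan-2-yl)tridecane-2,5,12-trione | BrCC(=O)[C@@H](C(C)C)CC(=O)[C@@H](C)CCC[C@@H](C)CC(=O)CO | intermediate
19 | methyl (5R,8S,12R)-15-hydroxy-8,12-dimethyl-4,7,14-trioxo-5-(propan-2-yl)-2-(triphenyl-λ5-phosphanylidene)pentadecanoate | COC(=O)C(CC(=O)[C@@H](C(C)C)CC(=O)[C@@H](C)CCC[C@@H](C)CC(=O)CO)=P(c1ccccc1)(c1ccccc1)c1ccccc1 | intermediate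
20 | methyl (5R,8S,12R)-8,12-dimethyl-4,7,14,15-tetraoxo-5-(propan-2-yl)-2-(triphenyl-λ5-phosphanylidene)pentadecanoate | COC(=O)C(CC(=O)[C@@H](C(C)C)CC(=O)[C@@H](C)CCC[C@@H](C)CC(=O)C=O)=P(c1ccccc1)(c1ccccc1)c1ccccc1 | intermediate
21 | methyl (1E,5R,9S,12R)-5,9-dimethyl-3,10,13-trioxo-12-(propan-2-yl)cyclotetradec-1-ene-1-carboxylate (dienophile) | COC(=O)/C1=C/C(=O)C[C@H](C)CCC[C@H](C)C(=O)C[C@H](C(C)C)C(=O)C1 | intermediate
22 | Cyrene, (1S,5R)-6,8-dioxabicyclo[3.2.1]octan-4-one | O=C1CC[C@H]2CO[C@@H]1O2 | starting material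
23 | (1S,4S,5R)-4-methyl-6,8-dioxabicyclo[3.2.1]octan-4-ol | C[C@]1(O)CC[C@H]2CO[C@@H]1O2 | intermediate
24 | [(2S,5S)-5,6-bis(acetyloxy)-5-methyloxan-2-yl]methyl acetate, both anomers | CC(=O)OC1O[C@@H](CC[C@]1(C)OC(C)=O)COC(C)=O | intermediate
25 | [(2S,5S,6R)-5-(acetyloxy)-5-methyl-6-[(trimethylsilyl)ethynyl]oxan-2-yl]methyl acetate | C[Si](C)(C)C#C[C@H]1O[C@@H](CC[C@]1(C)OC(C)=O)COC(C)=O | intermediate
26 | (2R,3S,6S)-2-ethynyl-6-(hydroxymethyl)-3-methyloxan-3-yl acetate | C#C[C@H]1O[C@@H](CC[C@]1(C)OC(C)=O)CO | intermediate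
27 | (2R,3S,6S)-2-ethenyl-6-(hydroxymethyl)-3-methyloxan-3-yl acetate | C=C[C@H]1O[C@@H](CC[C@]1(C)OC(C)=O)CO | intermediate
28 | (2R,3S,6S)-2-ethenyl-6-formyl-3-methyloxan-3-yl acetate | C=C[C@H]1O[C@@H](CC[C@]1(C)OC(C)=O)C=O | intermediate
29 | (2R,3S,6S)-2-ethenyl-3-methyl-6-[(trimethylsilyl)acetyl]oxan-3-yl acetate | C=C[C@H]1O[C@@H](CC[C@]1(C)OC(C)=O)C(=O)C[Si](C)(C)C | intermediate
30 | (2R,3S,6S)-6-acetyl-2-ethenyl-3-methyloxan-3-yl acetate | C=C[C@H]1O[C@@H](CC[C@]1(C)OC(C)=O)C(C)=O | intermediate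
31 | prop-2-yn-1-ol | C#CCO | starting material
32 | 4-(prop-1-en-2-yl)-2,5-dihydro-1,2-oxamagnesole (cyclic vinylmagnesium alkoxide) | C=C(C)C1=C[Mg]OC1 | intermediate
33 | (2Z)-3-iodo-2-(prop-1-en-2-yl)prop-2-en-1-ol | C=C(C)/C(CO)=C/I | intermediate
34 | (2Z)-2-(prop-1-en-2-yl)hex-2-en-4-yn-1-ol | C=C(C)/C(CO)=C/C#CC | intermediate
35 | chlorobis(cyclopentadienyl)[(2E,4Z)-6-hydroxy-5-(prop-1-en-2-yl)hexa-2,4-dien-2-yl]zirconium (rings drawn σ-bonded; hydroxyl held as zirconium alkoxide in the flask) | C=C(C)/C(CO)=C/C=C(\C)[Zr](Cl)(C1C=CC=C1)C1C=CC=C1 | intermediate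
36 | (2Z,4E)-5-iodo-2-(prop-1-en-2-yl)hexa-2,4-dien-1-ol | C=C(C)/C(CO)=C/C=C(\C)I | intermediate
37 | (2Z,4E)-5-iodo-2-(prop-1-en-2-yl)hexa-2,4-dienal | C=C(C)/C(C=O)=C/C=C(\C)I | intermediate
38 | dibutylboron enolate of 30 | C=C[C@H]1O[C@@H](CC[C@]1(C)OC(C)=O)C(=C)OB(CCCC)CCCC | intermediate
39 | (2R,3S,6S)-2-ethenyl-6-[(4Z,6E)-3-hydroxy-7-iodo-4-(prop-1-en-2-yl)octa-4,6-dienoyl]-3-methyloxan-3-yl acetate, carbinol epimers | C=C[C@H]1O[C@@H](CC[C@]1(C)OC(C)=O)C(=O)CC(O)/C(=C\C=C(/C)I)C(C)=C | intermediate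
40 | triethylsilyl ether of 39 | C=C[C@H]1O[C@@H](CC[C@]1(C)OC(C)=O)C(=O)CC(O[Si](CC)(CC)CC)/C(=C\C=C(/C)I)C(C)=C | intermediate
41 | (2R,3S,6S)-2-ethenyl-6-[(2R,5Z,7E)-2-hydroxy-8-iodo-5-(prop-1-en-2-yl)-4-[(triethylsilyl)oxy]nona-5,7-dien-2-yl]-3-methyloxan-3-yl acetate | C=C[C@H]1O[C@@H](CC[C@]1(C)OC(C)=O)[C@](C)(O)CC(O[Si](CC)(CC)CC)/C(=C\C=C(/C)I)C(C)=C | intermediate
42 | (2R,3S,6S)-6-[(2R,5Z,7E)-2,4-dihydroxy-8-iodo-5-(prop-1-en-2-yl)nona-5,7-dien-2-yl]-2-ethenyl-3-methyloxan-3-yl acetate, C4 epimers | C=C[C@H]1O[C@@H](CC[C@]1(C)OC(C)=O)[C@](C)(O)CC(O)/C(=C\C=C(/C)I)C(C)=C | intermediate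
43 | (2R,3S,6S)-2-ethenyl-6-[(2R,5Z,7E)-2-hydroxy-8-iodo-4-oxo-5-(prop-1-en-2-yl)nona-5,7-dien-2-yl]-3-methyloxan-3-yl acetate | C=C[C@H]1O[C@@H](CC[C@]1(C)OC(C)=O)[C@](C)(O)CC(=O)/C(=C\C=C(/C)I)C(C)=C | intermediate
44 | (2R,3S,6S)-6-[(2R,4R,5Z,7E)-2,4-dihydroxy-8-iodo-5-(prop-1-en-2-yl)nona-5,7-dien-2-yl]-2-ethenyl-3-methyloxan-3-yl acetate | C=C[C@H]1O[C@@H](CC[C@]1(C)OC(C)=O)[C@](C)(O)C[C@@H](O)/C(=C\C=C(/C)I)C(C)=C | intermediate
45 | B-alkyl-9-borabicyclo[3.3.1]nonane from hydroboration of the vinyl group of 44 | C(CB1C2CCCC1CCC2)[C@H]3O[C@@H](CC[C@]3(C)OC(C)=O)[C@](C)(O)C[C@@H](O)/C(=C\C=C(/C)I)C(C)=C | intermediate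
46 | (1S,2R,4R,5Z,7E,11R,12S)-2,4-dihydroxy-2,8,12-trimethyl-5-(prop-1-en-2-yl)-15-oxabicyclo[9.3.1]pentadeca-5,7-dien-12-yl acetate | C=C(C)/C1=C/C=C(\C)CC[C@H]2O[C@@H](CC[C@]2(C)OC(C)=O)[C@](C)(O)C[C@H]1O | intermediate
47 | (1S,2R,4R,5Z,7E,11R,12S)-2-hydroxy-2,8,12-trimethyl-5-(prop-1-en-2-yl)-15-oxabicyclo[9.3.1]pentadeca-5,7-diene-4,12-diyl diacetate (triene monomer) | C=C(C)/C1=C/C=C(\C)CC[C@H]2O[C@@H](CC[C@]2(C)OC(C)=O)[C@](C)(O)C[C@H]1OC(C)=O | intermediate
48 | CNP0235363.2 | COC(=O)[C@@]12CC(=O)[C@@H](C(C)C)CC(=O)[C@@H](C)CCC[C@@H](C)CC(=O)[C@@H]1CC(C)=C1[C@H]2/C=C(\C)CC[C@H]2O[C@@H](CC[C@]2(C)OC(C)=O)[C@](C)(O)C[C@H]1OC(C)=O | target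

## Step count and risks

Total step count: 33.
Longest linear sequence: 16 steps (steps 14–20, then 25–33).

The three steps most likely to fail:

Step 33, the Diels–Alder union. It must choose one regiochemistry, the ester-endo mode and one face of each macrocycle out of several possible adducts, and the selectivity is argued only from peripheral attack and the known behaviour of this monomer class. The fallback runs the cycloaddition one step earlier, with the free allylic alcohol 46 instead of 47, in a non-polar medium (or as its magnesium alkoxide with MgBr2·OEt2), so that the T14 hydroxyl binds the D10 carbonyl of 21 and delivers the dienophile to one diene face. This gives the 14-deacetyl adduct F1, which is acetylated at the secondary hydroxyl (Ac2O, pyridine, DMAP) to give 48. It sets out from 46 (with 21) and comes back to the route at 48.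

Step 31, the hydroboration/B-alkyl Suzuki macrocyclisation. It needs 9-BBN to pick the vinyl group in a polyene and the coupling to close a 14-membered ring. The fallback reverses the order of the two unions, so that the sp3–sp2 coupling is intermolecular and the ring is closed by an aldol reaction. The vinyl group of ketone 30 is hydroborated with 9-BBN (1.1 equiv, 0 °C) to the alkylborane F2, which is coupled (Pd(dppf)Cl2, AsPh3, Cs2CO3) with iodo-dienal 37 to the open-chain keto-aldehyde F3. Intramolecular aldol addition of the methyl ketone to the non-enolisable aldehyde (KN(SiMe3)2, THF, −78 °C, high dilution) gives the macrocyclic aldol F4. This is silylated to the silyl ether F5, treated with MeMgBr under chelation control to give the tertiary alcohol F6, desilylated to the diol F7, oxidised with MnO2 to the hydroxy ketone F8 and reduced with Me4NBH(OAc)3. It sets out from 30 and 37 and comes back to the route at 46.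

Step 8, the SN2 alkylation at the β-branched valine-derived triflate. The bulky β-keto ester enolate may eliminate or O-alkylate instead. The fallback changes the bond-forming order: triflate 12 is displaced by the small sodium salt of di-tert-butyl malonate to give the triester F9, and ester 9 is saponified (LiOH) to the acid F10 and converted ((COCl)2, cat. DMF) into the acid chloride F11. The sodium salt of F9 is C-acylated with F11 to the acylmalonate F12, and CF3CO2H with warming removes the three tert-butyl groups and two CO2. It sets out from 12 and 9 and comes back to the route at 14.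

## Further compounds

F1 | step 33 | 14-O-deacetyl target, Diels–Alder adduct of 21 and 46 | COC(=O)[C@@]12CC(=O)[C@@H](C(C)C)CC(=O)[C@@H](C)CCC[C@@H](C)CC(=O)[C@@H]1CC(C)=C1[C@H]2/C=C(\C)CC[C@H]2O[C@@H](CC[C@]2(C)OC(C)=O)[C@](C)(O)C[C@H]1O
F2 | step 31 | (2R,3S,6S)-6-acetyl-2-[2-(9-borabicyclo[3.3.1]nonan-9-yl)ethyl]-3-methyloxan-3-yl acetate | C(CB1C2CCCC1CCC2)[C@H]3O[C@@H](CC[C@]3(C)OC(C)=O)C(C)=O
F3 | step 31 | (2R,3S,6S)-6-acetyl-2-[(3E,5Z)-6-formyl-3,7-dimethylocta-3,5,7-trien-1-yl]-3-methyloxan-3-yl acetate | C=C(C)/C(C=O)=C/C=C(\C)CC[C@H]1O[C@@H](CC[C@]1(C)OC(C)=O)C(C)=O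
F4 | step 31 | (1S,5Z,7E,11R,12S)-4-hydroxy-8,12-dimethyl-2-oxo-5-(prop-1-en-2-yl)-15-oxabicyclo[9.3.1]pentadeca-5,7-dien-12-yl acetate, C4 epimers | C=C(C)/C1=C/C=C(\C)CC[C@H]2O[C@@H](CC[C@]2(C)OC(C)=O)C(=O)CC1O
F5 | step 31 | triethylsilyl ether of F4 | C=C(C)/C1=C/C=C(\C)CC[C@H]2O[C@@H](CC[C@]2(C)OC(C)=O)C(=O)CC1O[Si](CC)(CC)CC
F6 | step 31 | (1S,2R,5Z,7E,11R,12S)-2-hydroxy-2,8,12-trimethyl-5-(prop-1-en-2-yl)-4-[(triethylsilyl)oxy]-15-oxabicyclo[9.3.1]pentadeca-5,7-dien-12-yl acetate, C4 epimers | C=C(C)/C1=C/C=C(\C)CC[C@H]2O[C@@H](CC[C@]2(C)OC(C)=O)[C@](C)(O)CC1O[Si](CC)(CC)CC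
F7 | step 31 | (1S,2R,5Z,7E,11R,12S)-2,4-dihydroxy-2,8,12-trimethyl-5-(prop-1-en-2-yl)-15-oxabicyclo[9.3.1]pentadeca-5,7-dien-12-yl acetate, C4 epimers | C=C(C)/C1=C/C=C(\C)CC[C@H]2O[C@@H](CC[C@]2(C)OC(C)=O)[C@](C)(O)CC1O
F8 | step 31 | (1S,2R,5Z,7E,11R,12S)-2-hydroxy-2,8,12-trimethyl-4-oxo-5-(prop-1-en-2-yl)-15-oxabicyclo[9.3.1]pentadeca-5,7-dien-12-yl acetate | C=C(C)/C1=C/C=C(\C)CC[C@H]2O[C@@H](CC[C@]2(C)OC(C)=O)[C@](C)(O)CC1=O
F9 | step 8 | tri-tert-butyl (2S)-3-methylbutane-1,1,2-tricarboxylate | CC(C)[C@@H](C(C(=O)OC(C)(C)C)C(=O)OC(C)(C)C)C(=O)OC(C)(C)C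
F10 | step 8 | (2S,6R)-2,6-dimethylnon-8-enoic acid | OC(=O)[C@@H](C)CCC[C@@H](C)CC=C
F11 | step 8 | (2S,6R)-2,6-dimethylnon-8-enoyl chloride | ClC(=O)[C@@H](C)CCC[C@@H](C)CC=C
F12 | step 8 | tri-tert-butyl (2S)-1-[(2S,6R)-2,6-dimethylnon-8-enoyl]-3-methylbutane-1,1,2-tricarboxylate | CC(C)[C@@H](C(C(=O)OC(C)(C)C)(C(=O)OC(C)(C)C)C(=O)[C@@H](C)CCC[C@@H](C)CC=C)C(=O)OC(C)(C)C
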